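**Strategy.** Ring A is cut at C2–C3 and C5–C10. This leaves two three-carbon units: C3–C4–C5, in which C3 and C5 flank the quaternary C4, and C10–C1–C2. The key step exploits this matched 1,3-relationship. One amine-catalysed nitro-Michael/Henry [3+3] annulation makes both bonds. A 1,3-dinitropropane whose central carbon is the future C4 adds through C5 to the β,β-disubstituted enal carbon C10, and C3 then closes onto the aldehyde C2. The chiral pyrrolidine sets the quaternary C10, and all other ring stereocentres derive from it. The precursors are the achiral dinitro acetonide 5 and the acyclic enal 17, which carries C13. Ring B follows by a second nitro-Michael closure, and Bu3SnH then removes the nitro groups.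

Key step: step 11

Assumption: labdane numbering (C1–C20) is used for all intermediates, and α is the face opposite to the C20 methyl group. Centres that are erased or equilibrated later are carried as mixtures and are written without configuration unless one isomer is expected.

Step 1
Reactants: 1 2,2-dimethyl-1,3-dioxan-5-one; 2 nitromethane
Product: 4 2,2-dimethyl-5-(nitromethylidene)-1,3-dioxane, via nitro alcohol 3 (not isolated)
Conditions: MeNO2, Et3N (cat.), 0 to 23 °C; then MsCl, Et3N, CH2Cl2, −78 to 0 °C
Reagents that add atoms: none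
Why: A Henry addition to the ketone followed by mesylation and E1cB dehydration should give the β,β-disubstituted nitroalkene, and no stereocentre is formed.

Step 2
Reactants: 4 2,2-dimethyl-5-(nitromethylidene)-1,3-dioxane; 2 nitromethane
Product: 5 2,2-dimethyl-5,5-bis(nitromethyl)-1,3-dioxane
Conditions: MeNO2 (excess), DBU (cat.), THF, 0 °C
Reagents that add atoms: none
Why: A nitro-Michael addition to the nitroalkene builds the quaternary carbon C4, which stays non-stereogenic because its arms are pairwise identical.

Step 3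
Reactants: 6 (R)-5-methoxy-3-methyl-5-oxopentanoic acid (methyl hydrogen (R)-3-methylglutarate)
Product: 7 1-tert-butyl 5-methyl (S)-3-methylpentanedioate
Conditions: Boc2O, DMAP (cat.), t-BuOH, 23 °C
Reagents that add atoms: di-tert-butyl dicarbonate, CC(C)(C)OC(=O)OC(=O)OC(C)(C)C
Why: DMAP-catalysed esterification through the mixed carbonic anhydride differentiates the two carboxyl ends, and the chiral-pool centre C13 is not touched.

Step 4
Reactants: 7 1-tert-butyl 5-methyl (S)-3-methylpentanedioate
Product: 8 tert-butyl (S)-5-hydroxy-3-methylpentanoate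
Conditions: LiBH4, THF, 0 to 23 °C
Reagents that add atoms: none
Why: Chemoselective borohydride reduction should take the methyl ester and leave the hindered tert-butyl ester.

Step 5
Reactants: 8 tert-butyl (S)-5-hydroxy-3-methylpentanoate
Product: 9 tert-butyl (R)-5-iodo-3-methylpentanoate
Conditions: I2, PPh3, imidazole, CH2Cl2, 0 °C
Reagents that add atoms: iodine, II
Why: An Appel-type iodination of the primary alcohol gives the C11 electrophile; the descriptor changes only through the priority rules.

Step 6
Reactants: 10 acrolein; 11 methyl acetate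
Product: 12 methyl 3-hydroxypent-4-enoate (racemic)
Conditions: LDA, THF, −78 °C; then 10
Reagents that add atoms: none
Why: Aldol 1,2-addition of the lithium ester enolate to acrolein gives the C10–C9–C8–C7–C6 unit, and its carbinol centre is erased in step 13.

Step 7
Reactants: 12 methyl 3-hydroxypent-4-enoate; 9 tert-butyl (R)-5-iodo-3-methylpentanoate
Product: 13 1-tert-butyl 7-methyl (3S)-6-(1-hydroxyprop-2-en-1-yl)-3-methylheptanedioate (mixture at C8 and C9)
Conditions: LDA (2.2 equiv), THF/DMPU, −78 to −20 °C; then 9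
Reagents that add atoms: none
Why: Fráter–Seebach alkylation of the β-hydroxy ester dianion forms C9–C11; the new centre C9 need not be controlled because it is equilibrated in step 16.

Step 8
Reactants: 13 hydroxy diester
Product: 14 1-tert-butyl 7-methyl (3S)-6-{1-[(tert-butyldimethylsilyl)oxy]prop-2-en-1-yl}-3-methylheptanedioate
Conditions: TBSOTf, 2,6-lutidine, CH2Cl2, 0 °C
Reagents that add atoms: tert-butyldimethylsilyl triflate, CC(C)(C)[Si](C)(C)OS(=O)(=O)C(F)(F)F
Why: Silylation masks the C8 alcohol, so that C9–H is not flanked by a carbonyl group while the enal is built and used.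

Step 9
Reactants: 14 silyl ether diester
Product: 16 tert-butyl (3S)-6-acetyl-7-[(tert-butyldimethylsilyl)oxy]-3-methylnon-8-enoate, via Weinreb amide 15 (not isolated)
Conditions: MeNHOMe·HCl, iPrMgCl, THF, −20 °C; then MeMgBr, 0 °C
Reagents that add atoms: methylmagnesium bromide, C[Mg]Br
Why: A Weinreb ketone synthesis at the methyl ester installs C20 on C10, and the chelated tetrahedral adduct prevents over-addition.

Step 10
Reactants: 16 methyl ketone
Product: 17 tert-butyl (3S)-7-[(tert-butyldimethylsilyl)oxy]-3-methyl-6-[(2E)-4-oxobut-2-en-2-yl]non-8-enoate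
Conditions: t-BuN=CHCH2SiMe3, s-BuLi, THF, −78 °C; then 16, −78 to −20 °C; then aq. oxalic acid
Reagents that add atoms: N-tert-butyl-2-(trimethylsilyl)ethan-1-imine, CC(C)(C)N=CC[Si](C)(C)C; water, O
Why: A Peterson olefination with the lithiated α-silyl aldimine, followed by imine hydrolysis, adds C1 and C2 in one flask; the E-enal with the large C9 arm trans to the formyl group is the more stable isomer.

Step 11
Reactants: 5 2,2-dimethyl-5,5-bis(nitromethyl)-1,3-dioxane; 17 enal
Product: 19 ring A cyclohexanol (2α-OH, 3β-NO2 and 5-NO2 all equatorial; C10 quaternary with axial β-methyl and equatorial C9 arm; C4 spiro to the dioxane), via Michael adduct 18 (not isolated)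
Conditions: (R)-2-[diphenyl(trimethylsilyloxy)methyl]pyrrolidine (20 mol %), DABCO (20 mol %), CH2Cl2, 23 °C
Reagents that add atoms: none
Why: The pyrrolidine condenses with 17 to the E-configured iminium ion, a nitronate of 5 (DABCO) adds through C5 to C10 (bond C5–C10), hydrolysis of the enamine frees aldehyde 18, and the second nitronate carbon C3 adds to C2 (bond C2–C3). The sequence is the known organocatalytic nitro-Michael/Henry [3+3] annulation of 1,3-dinitropropanes with enals, joined to the known iminium-catalysed addition of nitroalkanes to β,β-disubstituted enals that builds quaternary carbons. Ring A closes in the Henry step in the 6-exo-trig mode through a chair in which the large C9 arm on C10 is equatorial and the C20 methyl is axial. C10 is controlled by the catalyst, whose CPh2(OSiMe3) group shields one face of the iminium ion so that C5 attacks the open face of the E-enal; C5, C3 and C2 are epimerisable (nitronate formation, reversible Henry step), should settle all-equatorial, and are erased in steps 13 and 15. C4 stays non-stereogenic because its two CH2O arms are still identical. The step needs 1,4- over 1,2-addition and only one Michael addition per dinitro unit: iminium activation directs the attack to C10, and the fast intramolecular Henry closure consumes the aldehyde and the second nitronate before they react further.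

Step 12
Reactants: 19 ring A cyclohexanol
Product: 20 ring A cyclohexanol with free allylic C8 alcohol
Conditions: Bu4NF, AcOH, THF, 0 to 23 °C
Reagents that add atoms: none
Why: Buffered fluoride desilylation frees the allylic alcohol, and the buffer should keep the β-nitro alcohol from retro-Henry cleavage.

Step 13
Reactants: 20 allylic alcohol
Product: 22 tert-butyl 2α-hydroxy-18,19-(isopropylidenedioxy)-3β,5-dinitro-8-oxo-17-norlabdan-15-oate (mixture at C5 and C9), via vinyl ketone 21 (not isolated)
Conditions: MnO2, CH2Cl2, 23 °C; then DBU (cat.)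
Reagents that add atoms: none
Why: MnO2 oxidises only the allylic alcohol, and the C5 nitronate then closes ring B by an intramolecular nitro-Michael addition (6-endo-trig) to the unhindered terminus C6; the configuration at C5 is erased in step 15.

Step 14
Reactants: 22 nitro decalone
Product: 23 the 2-O-(imidazol-1-ylthiocarbonyl) derivative of 22
Conditions: 1,1'-thiocarbonyldiimidazole, DMAP (cat.), ClCH2CH2Cl, 60 °C
Reagents that add atoms: 1,1'-thiocarbonyldiimidazole, S=C(n1ccnc1)n1ccnc1
Why: Thioacylation of the only free hydroxyl group prepares a Barton–McCombie-type radical precursor at C2.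

Step 15
Reactants: 23 thiocarbonyl derivative
Product: 24 tert-butyl 18,19-(isopropylidenedioxy)-8-oxo-17-norlabd-2-en-15-oate (5α-H, mixture at C9)
Conditions: Bu3SnH, AIBN, toluene, 110 °C
Reagents that add atoms: none
Why: The C2 radical expels the β-nitro group from C3 to give the C2=C3 alkene. Radical denitration of the tertiary C5 nitro group delivers hydrogen from the α face, because the β face is shielded by the C20 methyl and the axial CH2O arm on C4, and this sets the trans ring fusion.

Step 16
Reactants: 24 ene ketone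
Product: 26 tert-butyl 18,19-(isopropylidenedioxy)-8-oxo-17-norlabdan-15-oate (5α-H, 9α-H, 10β-methyl), via C9 epimer mixture 25 (not isolated)
Conditions: H2, Pd/C, EtOAc, 23 °C; then K2CO3 (cat.), MeOH, 23 °C
Reagents that add atoms: none
Why: Catalytic hydrogenation saturates C2=C3, and base equilibration next to the C8 ketone places the C9 side chain in the equatorial β position of the trans-decalin.

Step 17
Reactants: 26 acetonide ketone
Product: 27 tert-butyl 18,19-dihydroxy-8-oxo-17-norlabdan-15-oate
Conditions: AcOH/H2O (4:1), 40 °C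
Reagents that add atoms: none
Why: Mild acid hydrolysis of the isopropylidene acetal frees both hydroxymethyl groups and leaves the tert-butyl ester intact.

Step 18
Reactants: 27 diol
Product: 28 tert-butyl 18-acetoxy-19-hydroxy-8-oxo-17-norlabdan-15-oate
Conditions: AcCl (1.0 equiv), 2,4,6-collidine, CH2Cl2, −78 °C
Reagents that add atoms: acetyl chloride, CC(=O)Cl
Why: Kinetically selective acylation should take the equatorial 4α-CH2OH (C18) rather than the axial 4β-CH2OH (C19), which is 1,3-diaxial to the C20 methyl, and this choice sets the C4 stereocentre.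

Step 19
Reactants: 28 monoacetate
Product: 29 the 19-O-(imidazol-1-ylthiocarbonyl) derivative of 28
Conditions: 1,1'-thiocarbonyldiimidazole, DMAP (cat.), toluene, 80 °C
Reagents that add atoms: 1,1'-thiocarbonyldiimidazole, S=C(n1ccnc1)n1ccnc1
Why: Thioacylation of the remaining axial alcohol prepares its Barton–McCombie removal.

Step 20
Reactants: 29 thiocarbonyl derivative
Product: 30 tert-butyl 18-acetoxy-8-oxo-17-norlabdan-15-oate
Conditions: Bu3SnH, AIBN, toluene, 110 °C
Reagents that add atoms: none
Why: Barton–McCombie deoxygenation turns the axial CH2O group into the C19 methyl without touching C4.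

Step 21
Reactants: 30 keto acetate
Product: 31 tert-butyl 18-acetoxylabd-8(17)-en-15-oate
Conditions: Zn, CH2Br2, TiCl4, THF/CH2Cl2, 0 to 23 °C
Reagents that add atoms: dibromomethane, BrCBr
Why: Lombardo methylenation is non-basic, so it should convert the hindered C8 ketone into the exocyclic alkene without epimerising C9 or attacking the two esters.

Step 22
Reactants: 31 tert-butyl ester
Product: 32 (13S)-18-acetoxylabd-8(17)-en-15-oic acid (target)
Conditions: TMSOTf, 2,6-lutidine, CH2Cl2, 0 °C; then H2O
Reagents that add atoms: none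
Why: Silyl-triflate-mediated cleavage of the tert-butyl ester under buffered conditions should spare the acetate and avoid migration of the exocyclic double bond.

**Compound list**
1 | 2,2-dimethyl-1,3-dioxan-5-one | CC1(C)OCC(=O)CO1 | starting material
2 | nitromethane | C[N+](=O)[O-] | starting material
3 | 2,2-dimethyl-5-(nitromethyl)-1,3-dioxan-5-ol | CC1(C)OCC(O)(C[N+](=O)[O-])CO1 | intermediate
4 | 2,2-dimethyl-5-(nitromethylidene)-1,3-dioxane | CC1(C)OCC(=C[N+](=O)[O-])CO1 | intermediate
5 | 2,2-dimethyl-5,5-bis(nitromethyl)-1,3-dioxane | CC1(C)OCC(C[N+](=O)[O-])(C[N+](=O)[O-])CO1 | intermediate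
6 | (R)-5-methoxy-3-methyl-5-oxopentanoic acid | COC(=O)C[C@H](C)CC(=O)O | starting material
7 | 1-tert-butyl 5-methyl (S)-3-methylpentanedioate | COC(=O)C[C@H](C)CC(=O)OC(C)(C)C | intermediate
8 | tert-butyl (S)-5-hydroxy-3-methylpentanoate | OCC[C@H](C)CC(=O)OC(C)(C)C | intermediate
9 | tert-butyl (R)-5-iodo-3-methylpentanoate | ICC[C@H](C)CC(=O)OC(C)(C)C | intermediate
10 | acrolein | C=CC=O | starting material
11 | methyl acetate | COC(C)=O | starting material
12 | methyl 3-hydroxypent-4-enoate | COC(=O)CC(O)C=C | intermediate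
13 | 1-tert-butyl 7-methyl (3S)-6-(1-hydroxyprop-2-en-1-yl)-3-methylheptanedioate | COC(=O)C(CC[C@H](C)CC(=O)OC(C)(C)C)C(O)C=C | intermediate
14 | tert-butyldimethylsilyl ether of 13 | COC(=O)C(CC[C@H](C)CC(=O)OC(C)(C)C)C(O[Si](C)(C)C(C)(C)C)C=C | intermediate
15 | Weinreb amide from 14 | CON(C)C(=O)C(CC[C@H](C)CC(=O)OC(C)(C)C)C(O[Si](C)(C)C(C)(C)C)C=C | intermediate
16 | tert-butyl (3S)-6-acetyl-7-[(tert-butyldimethylsilyl)oxy]-3-methylnon-8-enoate | CC(=O)C(CC[C@H](C)CC(=O)OC(C)(C)C)C(O[Si](C)(C)C(C)(C)C)C=C | intermediate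
17 | tert-butyl (3S)-7-[(tert-butyldimethylsilyl)oxy]-3-methyl-6-[(2E)-4-oxobut-2-en-2-yl]non-8-enoate | O=C/C=C(\C)C(CC[C@H](C)CC(=O)OC(C)(C)C)C(O[Si](C)(C)C(C)(C)C)C=C | intermediate
18 | Michael adduct aldehyde (C5–C10 formed, C10 set) | O=CC[C@@](C)(C([N+](=O)[O-])C1(C[N+](=O)[O-])COC(C)(C)OC1)C(CC[C@H](C)CC(=O)OC(C)(C)C)C(O[Si](C)(C)C(C)(C)C)C=C | intermediate
19 | ring A cyclohexanol (2α-OH, 3β-NO2, equatorial 5-NO2, 10β-methyl) | [C@H]1([N+](=O)[O-])C2(COC(C)(C)OC2)[C@@H]([N+](=O)[O-])[C@H](O)C[C@]1(C)C(CC[C@H](C)CC(=O)OC(C)(C)C)C(O[Si](C)(C)C(C)(C)C)C=C | intermediate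
20 | desilylated ring A cyclohexanol | [C@H]1([N+](=O)[O-])C2(COC(C)(C)OC2)[C@@H]([N+](=O)[O-])[C@H](O)C[C@]1(C)C(CC[C@H](C)CC(=O)OC(C)(C)C)C(O)C=C | intermediate
21 | vinyl ketone | [C@H]1([N+](=O)[O-])C2(COC(C)(C)OC2)[C@@H]([N+](=O)[O-])[C@H](O)C[C@]1(C)C(CC[C@H](C)CC(=O)OC(C)(C)C)C(=O)C=C | intermediate
22 | tert-butyl 2α-hydroxy-18,19-(isopropylidenedioxy)-3β,5-dinitro-8-oxo-17-norlabdan-15-oate | O=C1CCC2([N+](=O)[O-])C3(COC(C)(C)OC3)[C@@H]([N+](=O)[O-])[C@H](O)C[C@]2(C)C1CC[C@H](C)CC(=O)OC(C)(C)C | intermediate
23 | 2-O-(imidazol-1-ylthiocarbonyl) derivative of 22 | O=C1CCC2([N+](=O)[O-])C3(COC(C)(C)OC3)[C@@H]([N+](=O)[O-])[C@H](OC(=S)n3ccnc3)C[C@]2(C)C1CC[C@H](C)CC(=O)OC(C)(C)C | intermediate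
24 | tert-butyl 18,19-(isopropylidenedioxy)-8-oxo-17-norlabd-2-en-15-oate (5α-H) | O=C1CC[C@H]2C3(COC(C)(C)OC3)C=CC[C@]2(C)C1CC[C@H](C)CC(=O)OC(C)(C)C | intermediate
25 | saturated ketone, C9 epimer mixture | O=C1CC[C@H]2C3(COC(C)(C)OC3)CCC[C@]2(C)C1CC[C@H](C)CC(=O)OC(C)(C)C | intermediate
26 | tert-butyl 18,19-(isopropylidenedioxy)-8-oxo-17-norlabdan-15-oate | O=C1CC[C@H]2C3(COC(C)(C)OC3)CCC[C@]2(C)[C@H]1CC[C@H](C)CC(=O)OC(C)(C)C | intermediate
27 | tert-butyl 18,19-dihydroxy-8-oxo-17-norlabdan-15-oate | O=C1CC[C@H]2C(CO)(CO)CCC[C@]2(C)[C@H]1CC[C@H](C)CC(=O)OC(C)(C)C | intermediate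
28 | tert-butyl 18-acetoxy-19-hydroxy-8-oxo-17-norlabdan-15-oate | O=C1CC[C@H]2[C@](CO)(COC(C)=O)CCC[C@]2(C)[C@H]1CC[C@H](C)CC(=O)OC(C)(C)C | intermediate
29 | 19-O-(imidazol-1-ylthiocarbonyl) derivative of 28 | O=C1CC[C@H]2[C@](COC(=S)n3ccnc3)(COC(C)=O)CCC[C@]2(C)[C@H]1CC[C@H](C)CC(=O)OC(C)(C)C | intermediate
30 | tert-butyl 18-acetoxy-8-oxo-17-norlabdan-15-oate | O=C1CC[C@H]2[C@](C)(COC(C)=O)CCC[C@]2(C)[C@H]1CC[C@H](C)CC(=O)OC(C)(C)C | intermediate
31 | tert-butyl 18-acetoxylabd-8(17)-en-15-oate | C=C1CC[C@H]2[C@](C)(COC(C)=O)CCC[C@]2(C)[C@H]1CC[C@H](C)CC(=O)OC(C)(C)C | intermediate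
32 | (13S)-18-acetoxylabd-8(17)-en-15-oic acid | C=C1CC[C@H]2[C@](C)(COC(C)=O)CCC[C@]2(C)[C@H]1CC[C@H](C)CC(=O)O | target

**Step count and risks**

Total step count: 22. Longest linear sequence: 19 steps (steps 3–5 and 7–22, from 6).

Steps most likely to fail:

1. **Step 11.** The intermolecular attack of a neopentyl-type nitronate on a β,β-disubstituted iminium ion with a branched β-substituent may be too slow. Dienamine formation, E/Z isomerisation of the enal and loss of facial selectivity could then take over. The fallback sets out from 17, 2 and 4 and changes the order of bond formation.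
   - The hindered C5–C10 bond is made first with the smallest nucleophile. Nitromethane 2 adds to 17 under the same pyrrolidine catalysis to give the γ-nitro aldehyde F1.
   - The primary nitronate of this γ-nitro aldehyde F1 is then added (DBU, cat.) to nitroalkene 4, which builds C4–C5.
   - The adduct is 18, which closes by the Henry reaction, so the route is rejoined at 19.

2. **Step 10.** The strongly basic lithio aldimine may enolise the α-branched ketone and trigger β-elimination of the silyloxy group instead of adding to the carbonyl group. The fallback sets out from 16.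
   - CeCl3-promoted addition of ethynylmagnesium bromide gives the tertiary propargylic alcohol F2.
   - A Meyer–Schuster rearrangement (Ph3PAuNTf2, cat., wet MeOH) converts this propargylic alcohol F2 into the enal under non-basic conditions, so the route is rejoined at 17.

3. **Step 18.** Discrimination between the equatorial and the axial hydroxymethyl group by a small acylating agent may be poor, which would scramble C4. The fallback sets out from 27 and separates differentiation from acetate introduction.
   - The bulky TBDPSCl (imidazole, DMF, 0 °C) silylates the equatorial alcohol to give the silyl ether alcohol F3.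
   - Thiocarbonyldiimidazole gives the thiocarbonyl derivative F4.
   - Bu3SnH/AIBN gives the 19-methyl silyl ether F5.
   - Bu4NF gives the primary alcohol F6.
   - Ac2O/pyridine leads back to the route at 30.

Further compounds
F1 | step 11 | γ-nitro aldehyde from 17 and nitromethane (C10 set) | O=CC[C@@](C)(C[N+](=O)[O-])C(CC[C@H](C)CC(=O)OC(C)(C)C)C(O[Si](C)(C)C(C)(C)C)C=C
F2 | step 10 | tert-butyl (3S)-7-[(tert-butyldimethylsilyl)oxy]-6-(2-hydroxybut-3-yn-2-yl)-3-methylnon-8-enoate | C#CC(C)(O)C(CC[C@H](C)CC(=O)OC(C)(C)C)C(O[Si](C)(C)C(C)(C)C)C=C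
F3 | step 18 | tert-butyl 18-[(tert-butyldiphenylsilyl)oxy]-19-hydroxy-8-oxo-17-norlabdan-15-oate | O=C1CC[C@H]2[C@](CO)(CO[Si](c3ccccc3)(c3ccccc3)C(C)(C)C)CCC[C@]2(C)[C@H]1CC[C@H](C)CC(=O)OC(C)(C)C
F4 | step 18 | 19-O-(imidazol-1-ylthiocarbonyl) derivative of F3 | O=C1CC[C@H]2[C@](COC(=S)n3ccnc3)(CO[Si](c3ccccc3)(c3ccccc3)C(C)(C)C)CCC[C@]2(C)[C@H]1CC[C@H](C)CC(=O)OC(C)(C)C
F5 | step 18 | tert-butyl 18-[(tert-butyldiphenylsilyl)oxy]-8-oxo-17-norlabdan-15-oate | O=C1CC[C@H]2[C@](C)(CO[Si](c3ccccc3)(c3ccccc3)C(C)(C)C)CCC[C@]2(C)[C@H]1CC[C@H](C)CC(=O)OC(C)(C)C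
F6 | step 18 | tert-butyl 18-hydroxy-8-oxo-17-norlabdan-15-oate | O=C1CC[C@H]2[C@](C)(CO)CCC[C@]2(C)[C@H]1CC[C@H](C)CC(=O)OC(C)(C)C
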